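**Strategy**

Everything rests on disconnecting the cyclohexene ring between its chain-bearing methine C6 and its gem-dimethyl carbon C1 (carotenoid locants). The key step exploits the 1,3-relationship of C1 to the carbinol carbon C3 and the ring C4=C5 double bond: at the 3-oxo level C1 is an enone β-carbon, and C6, α to a C7 ester and vinylogous to the ketone, is a soft nucleophile. One operation joins mesityl oxide and ethyl but-2-ynoate to an acyclic 3-oxidotrienoate, which closes C6–C1 by 6-endo Michael addition and delivers the complete ring. The labile C6 centre is then set with C3 by enzymatic dynamic reduction, and a tetrazolyl sulfone joins the ring to crocetin dialdehyde.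

Key step: step 1

Assumption: all-E crocetin dialdehyde is taken as a purchasable C20 building block; C1 to C8′ in the text are carotenoid locants (C1 gem-dimethyl carbon, C3 carbinol carbon, C6 chain-bearing ring carbon), while compound names use systematic numbering.

**Route**

Step 1
Reactants: 1 mesityl oxide (4-methylpent-3-en-2-one); 2 ethyl but-2-ynoate
Product: 6 ethyl 2,6,6-trimethyl-4-oxocyclohex-2-ene-1-carboxylate (racemate), via lithium 4-methylpenta-1,3-dien-2-olate 3 (not isolated), via lithium trienolate 4 (not isolated), via cyclic lithium enolate 5 (not isolated)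
Conditions: LiN(i-Pr)2, THF, −78 °C; then 2, −78 °C to rt; then EtOH, 60 °C; AcOH quench
Reagents that add atoms: none
Why: LiN(i-Pr)2 deprotonates the α′-methyl of 1 kinetically to the cross-conjugated 2-oxidodiene 3, whose CH2 terminus adds to the β-carbon of ynoate 2 (the future C4–C5 bond) and, after proton transfer, gives the 3-oxidotrienoate 4. Ring closure then joins the ester-bearing carbon C6 to the gem-dimethyl β-carbon C1 of the enone, as a 6-endo-trig intramolecular Michael addition of the vinylogous ester enolate (equivalently a disrotatory 6π electrocyclisation of the oxidohexatriene); the closest known reaction types are the Michael–Michael (anionic Diels–Alder) annulation of cross-conjugated ketone dienolates with unsaturated esters and the base isomerisation of phorone to isophorone. The only new stereocentre, C6, forms without control and is deliberately left labile (α to the ester, γ to the enone) so that step 2 can set it. The step needs α′- over γ-deprotonation of 1 (secured by the kinetic base at −78 °C), attack at the methyl-bearing alkyne carbon (the only β-position of 2) and C- over O-cyclisation; any 2-pyranone formed by O-acylation should be reopened by lithium ethoxide in the ethanol stage and drain into the carbocycle, whose doubly stabilised enolate 5 is the thermodynamic sink. The acidic quench protonates 5 at C6 to give the ring-conjugated enone 6.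

Step 2
Reactants: 6 ethyl 2,6,6-trimethyl-4-oxocyclohex-2-ene-1-carboxylate (racemate)
Product: 7 ethyl (1R,4R)-4-hydroxy-2,6,6-trimethylcyclohex-2-ene-1-carboxylate
Conditions: ketoreductase (NADPH-dependent alcohol dehydrogenase, chosen from a panel), NADP+ (cat.), i-PrOH, triethanolamine buffer pH 8.5, DMSO (10 vol%), 30 °C
Reagents that add atoms: none
Why: Enzymatic dynamic kinetic resolution by asymmetric carbonyl reduction: the ketoreductase should accept only the (6R)-ketone and deliver hydride to the face that gives the (3R)-carbinol trans to the ester, while the unreacted enantiomer racemises through the achiral vinylogous enolate, so the enzyme sets both stereocentres.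

Step 3
Reactants: 7 ethyl (1R,4R)-4-hydroxy-2,6,6-trimethylcyclohex-2-ene-1-carboxylate
Product: 8 ethyl (1R,4R)-4-[(tert-butyldimethylsilyl)oxy]-2,6,6-trimethylcyclohex-2-ene-1-carboxylate
Conditions: t-BuMe2SiCl, imidazole, DMF, rt
Reagents that add atoms: tert-butyldimethylsilyl chloride, CC(C)(C)[Si](C)(C)Cl
Why: Silylation of the secondary allylic alcohol masks C3–OH so that only the primary alcohol made in step 4 is activated in step 5.

Step 4
Reactants: 8 ethyl (1R,4R)-4-[(tert-butyldimethylsilyl)oxy]-2,6,6-trimethylcyclohex-2-ene-1-carboxylate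
Product: 9 [(1R,4R)-4-[(tert-butyldimethylsilyl)oxy]-2,6,6-trimethylcyclohex-2-en-1-yl]methanol
Conditions: LiAlH4, THF, 0 °C
Reagents that add atoms: none
Why: Hydride reduction of the hindered ester to the primary alcohol proceeds by direct addition without enolisation, so C6 keeps its configuration, and the silyl ether is inert to LiAlH4.

Step 5
Reactants: 9 [(1R,4R)-4-[(tert-butyldimethylsilyl)oxy]-2,6,6-trimethylcyclohex-2-en-1-yl]methanol
Product: 10 5-({[(1R,4R)-4-[(tert-butyldimethylsilyl)oxy]-2,6,6-trimethylcyclohex-2-en-1-yl]methyl}sulfanyl)-1-phenyl-1H-tetrazole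
Conditions: 1-phenyl-1H-tetrazole-5-thiol, PPh3, diisopropyl azodicarboxylate, THF, 0 °C to rt
Reagents that add atoms: 1-phenyl-1H-tetrazole-5-thiol, Sc1nnnn1-c1ccccc1
Why: Mitsunobu thioetherification: the acidic tetrazolethiol displaces the activated primary alkoxyphosphonium by SN2 at C7, which is not a stereocentre.

Step 6
Reactants: 10 5-({[(1R,4R)-4-[(tert-butyldimethylsilyl)oxy]-2,6,6-trimethylcyclohex-2-en-1-yl]methyl}sulfanyl)-1-phenyl-1H-tetrazole
Product: 11 5-({[(1R,4R)-4-[(tert-butyldimethylsilyl)oxy]-2,6,6-trimethylcyclohex-2-en-1-yl]methyl}sulfonyl)-1-phenyl-1H-tetrazole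
Conditions: (NH4)6Mo7O24·4H2O (cat.), 30% aq H2O2, EtOH, 0 °C to rt
Reagents that add atoms: hydrogen peroxide, OO
Why: Molybdate-catalysed peroxide oxidation of sulfide to sulfone is chemoselective for sulfur over the hindered trisubstituted ring alkene and compatible with the silyl ether.

Step 7
Reactants: 11 5-({[(1R,4R)-4-[(tert-butyldimethylsilyl)oxy]-2,6,6-trimethylcyclohex-2-en-1-yl]methyl}sulfonyl)-1-phenyl-1H-tetrazole; 12 crocetin dialdehyde ((2E,4E,6E,8E,10E,12E,14E)-2,6,11,15-tetramethylhexadeca-2,4,6,8,10,12,14-heptaenedial)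
Product: 14 (2E,4E,6E,8E,10E,12E,14E,16E)-17-[(1R,4R)-4-[(tert-butyldimethylsilyl)oxy]-2,6,6-trimethylcyclohex-2-en-1-yl]-2,6,11,15-tetramethylheptadeca-2,4,6,8,10,12,14,16-octaenal, via C7-potassiated tetrazolyl sulfone 13 (not isolated)
Conditions: KN(SiMe3)2, THF, −78 °C; then 12 (3 equiv), −78 °C to rt; aqueous work-up
Reagents that add atoms: none
Why: Julia–Kocienski olefination: the premetalated tetrazolyl sulfone adds to one formyl group of 12 (used in excess so that the second stays free), and Smiles rearrangement with anti elimination of sulfur dioxide and tetrazololate should give the E-configured C7=C8 bond without touching the non-acidic C6–H.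

Step 8
Reactants: 14 (2E,4E,6E,8E,10E,12E,14E,16E)-17-[(1R,4R)-4-[(tert-butyldimethylsilyl)oxy]-2,6,6-trimethylcyclohex-2-en-1-yl]-2,6,11,15-tetramethylheptadeca-2,4,6,8,10,12,14,16-octaenal
Product: 15 (2E,4E,6E,8E,10E,12E,14E,16E)-17-[(1R,4R)-4-[(tert-butyldimethylsilyl)oxy]-2,6,6-trimethylcyclohex-2-en-1-yl]-2,6,11,15-tetramethylheptadeca-2,4,6,8,10,12,14,16-octaen-1-ol
Conditions: NaBH4, THF/MeOH, 0 °C
Reagents that add atoms: none
Why: Borohydride 1,2-reduction of the conjugated polyenal gives the primary allylic alcohol, as in retinal to retinol, and leaves the silyl ether and the polyene untouched.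

Step 9
Reactants: 15 (2E,4E,6E,8E,10E,12E,14E,16E)-17-[(1R,4R)-4-[(tert-butyldimethylsilyl)oxy]-2,6,6-trimethylcyclohex-2-en-1-yl]-2,6,11,15-tetramethylheptadeca-2,4,6,8,10,12,14,16-octaen-1-ol
Product: 16 (1R,4R)-4-[(1E,3E,5E,7E,9E,11E,13E,15E)-17-hydroxy-3,7,12,16-tetramethylheptadeca-1,3,5,7,9,11,13,15-octaen-1-yl]-3,5,5-trimethylcyclohex-2-en-1-ol ((3R,6R)-8′-apo-ε-carotene-3,8′-diol, CNP0292981.1)
Conditions: Bu4NF, THF, 0 °C to rt, dark, argon; aqueous work-up
Reagents that add atoms: none
Why: Fluoride-mediated desilylation under non-acidic conditions spares the acid-labile allylic carbinol at C3 and the polyene and releases the target.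

**Compound list**

1 | mesityl oxide (4-methylpent-3-en-2-one) | CC(=O)C=C(C)C | starting material
2 | ethyl but-2-ynoate | CC#CC(=O)OCC | starting material
3 | lithium 4-methylpenta-1,3-dien-2-olate | [Li+].[O-]C(=C)C=C(C)C | intermediate
4 | lithium salt of ethyl 3,7-dimethyl-5-oxidoocta-2,4,6-trienoate (acyclic trienolate) | [Li+].CCOC(=O)C=C(C)C=C([O-])C=C(C)C | intermediate
5 | lithium 4-(ethoxycarbonyl)-3,5,5-trimethylcyclohexa-1,3-dien-1-olate | [Li+].CCOC(=O)C1=C(C)C=C([O-])CC1(C)C | intermediate
6 | ethyl 2,6,6-trimethyl-4-oxocyclohex-2-ene-1-carboxylate (racemate) | CCOC(=O)C1C(C)=CC(=O)CC1(C)C | intermediate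
7 | ethyl (1R,4R)-4-hydroxy-2,6,6-trimethylcyclohex-2-ene-1-carboxylate | CC1=C[C@H](O)CC(C)(C)[C@H]1C(=O)OCC | intermediate
8 | ethyl (1R,4R)-4-[(tert-butyldimethylsilyl)oxy]-2,6,6-trimethylcyclohex-2-ene-1-carboxylate | CC1=C[C@H](O[Si](C)(C)C(C)(C)C)CC(C)(C)[C@H]1C(=O)OCC | intermediate
9 | [(1R,4R)-4-[(tert-butyldimethylsilyl)oxy]-2,6,6-trimethylcyclohex-2-en-1-yl]methanol | CC1=C[C@H](O[Si](C)(C)C(C)(C)C)CC(C)(C)[C@H]1CO | intermediate
10 | 5-({[(1R,4R)-4-[(tert-butyldimethylsilyl)oxy]-2,6,6-trimethylcyclohex-2-en-1-yl]methyl}sulfanyl)-1-phenyl-1H-tetrazole | CC1=C[C@H](O[Si](C)(C)C(C)(C)C)CC(C)(C)[C@H]1CSc1nnnn1-c1ccccc1 | intermediate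
11 | 5-({[(1R,4R)-4-[(tert-butyldimethylsilyl)oxy]-2,6,6-trimethylcyclohex-2-en-1-yl]methyl}sulfonyl)-1-phenyl-1H-tetrazole | CC1=C[C@H](O[Si](C)(C)C(C)(C)C)CC(C)(C)[C@H]1CS(=O)(=O)c1nnnn1-c1ccccc1 | intermediate
12 | crocetin dialdehyde ((2E,4E,6E,8E,10E,12E,14E)-2,6,11,15-tetramethylhexadeca-2,4,6,8,10,12,14-heptaenedial) | O=C/C(C)=C/C=C/C(C)=C/C=C/C=C(C)/C=C/C=C(\C)C=O | starting material
13 | potassium salt of sulfone 11, deprotonated at the sulfonyl-bearing CH2 (C7) | [K+].CC1=C[C@H](O[Si](C)(C)C(C)(C)C)CC(C)(C)[C@H]1[CH-]S(=O)(=O)c1nnnn1-c1ccccc1 | intermediate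
14 | (2E,4E,6E,8E,10E,12E,14E,16E)-17-[(1R,4R)-4-[(tert-butyldimethylsilyl)oxy]-2,6,6-trimethylcyclohex-2-en-1-yl]-2,6,11,15-tetramethylheptadeca-2,4,6,8,10,12,14,16-octaenal | CC1=C[C@H](O[Si](C)(C)C(C)(C)C)CC(C)(C)[C@H]1/C=C/C(C)=C/C=C/C(C)=C/C=C/C=C(C)/C=C/C=C(\C)C=O | intermediate
15 | (2E,4E,6E,8E,10E,12E,14E,16E)-17-[(1R,4R)-4-[(tert-butyldimethylsilyl)oxy]-2,6,6-trimethylcyclohex-2-en-1-yl]-2,6,11,15-tetramethylheptadeca-2,4,6,8,10,12,14,16-octaen-1-ol | CC1=C[C@H](O[Si](C)(C)C(C)(C)C)CC(C)(C)[C@H]1/C=C/C(C)=C/C=C/C(C)=C/C=C/C=C(C)/C=C/C=C(\C)CO | intermediate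
16 | (1R,4R)-4-[(1E,3E,5E,7E,9E,11E,13E,15E)-17-hydroxy-3,7,12,16-tetramethylheptadeca-1,3,5,7,9,11,13,15-octaen-1-yl]-3,5,5-trimethylcyclohex-2-en-1-ol | CC1=C[C@H](O)CC(C)(C)[C@H]1/C=C/C(C)=C/C=C/C(C)=C/C=C/C=C(C)/C=C/C=C(\C)CO | target

**Step count**

Total steps: 9. Longest linear sequence: 9 steps (1 and 2 to 16; 12 enters in step 7 as a purchased fragment).

**Steps most likely to fail**

Step 1. The annulation may be diverted before the ring bond forms: O-acylative lactonisation of the adduct, oligomerisation of the ynoate, or a sluggish Michael closure onto the hindered β,β-dimethyl enone. Fallback: the ring bond is made in a separate operation from an isolated heterocycle. Setting out from 1 and 2, the dienolate addition is run without the ethanol stage and the crude adduct is heated with AcOH in toluene, so that 4 lactonises to 4-methyl-6-(2-methylprop-1-en-1-yl)-2H-pyran-2-one F1. Purified F1 is then heated with LiOEt in EtOH; ethoxide opens the lactone back to trienolate 4, which closes C6–C1 under thermodynamic control through 5, and the route is rejoined at 6.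

Step 2. Racemisation at C6 may be too slow at a pH the enzyme tolerates, which would leave a simple kinetic resolution, or no ketoreductase may combine the required enantiomer and face selectivity. Fallback: non-enzymatic reduction followed by hydrolase resolution with recycling. From 6, Luche reduction (NaBH4, CeCl3·7H2O, MeOH) should give ethyl 4-hydroxy-2,6,6-trimethylcyclohex-2-ene-1-carboxylate F2 as a racemic cis/trans mixture. The trans racemate is separated by chromatography and acylated with vinyl acetate and an immobilised lipase chosen by screening, to give ethyl (1R,4R)-4-acetoxy-2,6,6-trimethylcyclohex-2-ene-1-carboxylate F3 beside unreacted enantiomer. F3 is ethanolysed (K2CO3, EtOH) and the route is rejoined at 7; the unwanted isomers of F2 are reoxidised with MnO2 to 6 and recycled.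

Step 7. The olefination may run twice on the dial, lose E selectivity at the new C7=C8 bond, or be undercut by vinylogous deprotonation of the polyenal by the sulfonyl carbanion. Fallback: phosphorus-ylide olefination with thermodynamic stereocorrection. From 9, iodine, PPh3 and imidazole in CH2Cl2 should give tert-butyl{[(1R,4R)-4-(iodomethyl)-3,5,5-trimethylcyclohex-2-en-1-yl]oxy}dimethylsilane F4. Heating F4 with PPh3 in MeCN gives {[(1R,4R)-4-[(tert-butyldimethylsilyl)oxy]-2,6,6-trimethylcyclohex-2-en-1-yl]methyl}triphenylphosphonium iodide F5. NaN(SiMe3)2 in THF at −78 °C converts F5 into {[(1R,4R)-4-[(tert-butyldimethylsilyl)oxy]-2,6,6-trimethylcyclohex-2-en-1-yl]methylidene}triphenylphosphorane F6, which is added to excess 12. The Wittig product is expected to be rich in the (16Z)-isomer of 14, (2E,4E,6E,8E,10E,12E,14E,16Z)-17-[(1R,4R)-4-[(tert-butyldimethylsilyl)oxy]-2,6,6-trimethylcyclohex-2-en-1-yl]-2,6,11,15-tetramethylheptadeca-2,4,6,8,10,12,14,16-octaenal F7. Catalytic iodine in CH2Cl2 under daylight should equilibrate it to the all-E aldehyde, and the route is rejoined at 14.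

Further compounds
F1 | step 1 | 4-methyl-6-(2-methylprop-1-en-1-yl)-2H-pyran-2-one | CC(C)=CC1=CC(C)=CC(=O)O1
F2 | step 2 | ethyl 4-hydroxy-2,6,6-trimethylcyclohex-2-ene-1-carboxylate (racemic cis/trans mixture) | CCOC(=O)C1C(C)=CC(O)CC1(C)C
F3 | step 2 | ethyl (1R,4R)-4-acetoxy-2,6,6-trimethylcyclohex-2-ene-1-carboxylate | CC1=C[C@H](OC(C)=O)CC(C)(C)[C@H]1C(=O)OCC
F4 | step 7 | tert-butyl{[(1R,4R)-4-(iodomethyl)-3,5,5-trimethylcyclohex-2-en-1-yl]oxy}dimethylsilane | CC1=C[C@H](O[Si](C)(C)C(C)(C)C)CC(C)(C)[C@H]1CI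
F5 | step 7 | {[(1R,4R)-4-[(tert-butyldimethylsilyl)oxy]-2,6,6-trimethylcyclohex-2-en-1-yl]methyl}triphenylphosphonium iodide | [I-].CC1=C[C@H](O[Si](C)(C)C(C)(C)C)CC(C)(C)[C@H]1C[P+](c1ccccc1)(c1ccccc1)c1ccccc1
F6 | step 7 | {[(1R,4R)-4-[(tert-butyldimethylsilyl)oxy]-2,6,6-trimethylcyclohex-2-en-1-yl]methylidene}triphenylphosphorane | CC1=C[C@H](O[Si](C)(C)C(C)(C)C)CC(C)(C)[C@H]1C=P(c1ccccc1)(c1ccccc1)c1ccccc1
F7 | step 7 | (2E,4E,6E,8E,10E,12E,14E,16Z)-17-[(1R,4R)-4-[(tert-butyldimethylsilyl)oxy]-2,6,6-trimethylcyclohex-2-en-1-yl]-2,6,11,15-tetramethylheptadeca-2,4,6,8,10,12,14,16-octaenal | CC1=C[C@H](O[Si](C)(C)C(C)(C)C)CC(C)(C)[C@H]1/C=C\C(C)=C\C=C\C(C)=C\C=C\C=C(C)\C=C\C=C(/C)C=O
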